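4 questions are open here, and the quantity to follow is how fast the other mono adduct is lost once the substrate reading has fallen.

| flask | substrate | partner | remark | time |
|---|---|---|---|---|
| epsilon | 0.050 M | 0.084 M | run made earlier |  |
| eta | 0.050 M | 0.14 M | run made earlier |  |
| gamma | 0.050 M | 0.23 M | run made earlier |  |
| violet | 0.050 M | 0.200 M |  | 12 min |
| grey | 0.050 M | 0.100 M |  | 12 min |
| amber | 0.050 M | 0.150 M |  | 12 min |

- epsilon (time / min: other mono adduct / %, first product / %, substrate / %): 0.833: 25.8, 17.3, 16.6; 2.00: 30.9, 18.5, 2.4; 4.00: 29.0, 18.2, 3.9; 6.00: 29.0, 18.4, 1.0; 8.00: 28.0, 20.4, 1.2
- eta (time / min: other mono adduct / %, first product / %, substrate / %): 0.833: 36.2, 23.0, 9.3; 2.00: 36.5, 21.1, 3.5; 4.00: 31.6, 21.9, 0.6; 6.00: 29.5, 19.9, 2.9; 8.00: 27.4, 19.0, 2.3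
- gamma (time / min: other mono adduct / %, first product / %, substrate / %): 0.833: 44.7, 25.5, 2.3; 2.00: 36.8, 23.8, 0; 4.00: 28.9, 22.2, 0.6; 6.00: 23.3, 19.9, 0; 8.00: 20.7, 22.6, 0

(readings scatter by 1 percentage point)

- which of these holds the largest part of the substrate at the end of violet (first product / double product / substrate / other mono adduct)
- which of these holds the largest part of the substrate at the end of grey (first product / double product / substrate / other mono adduct)
- which of these holds the largest part of the substrate at the end of amber (first product / double product / substrate / other mono adduct)
- final other mono adduct in grey, as a percentage of the substrate charged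

- percent here means substrate units held: one self-condensation product counts as two
- what may be going on: substrate + partner -> first product; substrate + partner -> other mono adduct; substrate <-> dormant form; 2 substrate -> self-condensation product; partner + first product -> double product; partner -> decomposed reagent; partner + other mono adduct -> double product

You can turn the partner charge and the time; the substrate charge stays at 0.050 M. By hand, more partner should lift the other mono adduct early, and the runs read so at 2.00 min: 30.9% at 0.084 M, 36.5% at 0.14 M, 36.8% at 0.23 M. More partner should also quicken the later loss of the other mono adduct. If each substrate took one partner, the excess partner left is the partner charge minus the substrate charge. With that excess held constant the loss is pseudo-first-order, and it integrates to ln([other mono adduct] at 2.00 min / [other mono adduct] at t) = κ × excess × elapsed time. The gamma run gives 0.533 L mol⁻¹ min⁻¹ for κ, the loss constant per unit of excess partner. Epsilon reads 0.483 L mol⁻¹ min⁻¹ and eta 0.531 L mol⁻¹ min⁻¹.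

Time acts through the same exponent. For grey, interpolating between epsilon and eta gives a start of 32.5% at 2.00 min. The excess of 0.0500 M gives a loss of 0.0266 min⁻¹, so my reckoning for 12 min is 24.9%.

The forecast says double product for violet, other mono adduct for grey and double product for amber, with 26% (23% to 29%) for n, on a decay “which scales with the partner left over”. Its number stands above mine.

The flask gives double product, other mono adduct and double product, and grey ends at 27.2%, which is 2.3 percentage points above my reckoning.

    substrate + partner → first product (k = 0.106 L mol⁻¹ s⁻¹)
    substrate + partner → other mono adduct (k = 0.188 L mol⁻¹ s⁻¹)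
    substrate ⇌ dormant form (K = 21.3, k = 0.0169 s⁻¹)
    2 substrate → self-condensation product (k = 0.0157 L mol⁻¹ s⁻¹)
    partner + first product → double product (k = 0.00675 L mol⁻¹ s⁻¹)
    partner → decomposed reagent (k = 0.00162 s⁻¹)
    partner + other mono adduct → double product (k = 0.0175 L mol⁻¹ s⁻¹)

In grey the other mono adduct is made at 0.346 of the rate it is used up at 3.79 min, and at 0.472 at 12.0 min, both below one, and κ was read as a net fall. The forecast on grey would be wrong if a run showed double product ahead, the order amber has at 0.150 M.

In a neighbouring flask, the same as grey but with 0.17 M of partner, κ on a start interpolated between eta and gamma gives 19.3%. The computed neighbour holds 22.3% of other mono adduct at 12.0 min, with double product ahead at 34.7%.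

Readings and results come from a simulation for substances that don't exist; the scatter is artificial.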